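The data are calculated on assumed constants; the scatter is artificial.

3 questions stand on this flask, and I answer them with one number: how long the flask keeps working.

| flask | X | E | J | time |
|---|---|---|---|---|
| Friday's | 0.300 M | 0.450 M | 0.00900 M |  |
| Sunday's | 0.180 M | 0.330 M | 0.00900 M |  |
| Tuesday's | 0.300 M | 0.450 M | 0.0130 M |  |
| Monday's | 0.300 M | 0.450 M | 0.00900 M | 220 h |

| run | time / h | [Q] / M |
|---|---|---|
| Friday's run | 3.5 | 0.100 |
| Friday's run | 6.7 | 0.131 |
| Friday's run | 13 | 0.149 |
| Friday's run | 24 | 0.173 |
| Friday's run | 46 | 0.178 |
| Friday's run | 88 | 0.178 |
| Sunday's run | 3.5 | 0.051 |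
| Sunday's run | 6.7 | 0.073 |
| Sunday's run | 13 | 0.084 |
| Sunday's run | 24 | 0.090 |
| Sunday's run | 46 | 0.101 |
| Sunday's run | 88 | 0.104 |
| Tuesday's run | 3.5 | 0.131 |
| Tuesday's run | 6.7 | 0.159 |
| Tuesday's run | 13 | 0.175 |
| Tuesday's run | 24 | 0.191 |
| Tuesday's run | 46 | 0.190 |
| Tuesday's run | 88 | 0.204 |

(readings scatter by 0.003 M)

- how the opening rate goes with [J] round the charge of the Friday's run: the exponent of the rate at two percent of X gone to Q
- the Sunday's run starts with 0.120 M less of X and of E than the Friday's run, and with no Q. Compared where both hold the same amount of X, once fifteen percent of what the Sunday's run was charged with has turned into Q, is the Sunday's run faster, slower or alike (within a tenth)?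
- Q in the Monday's run at 220 h, as a share of the X charged

- Overall: X + E -> Q, with J as catalyst.
- Constant volume, constant temperature.
- An order is taken over about fifteen percent of the charge, up and down.

1. Friday's run flattens at cQ = 0.178 M, the mean of its last two readings. That is 59.3% of the X charged. By the balance on Q, 0.122 M of X is still there, so Friday's run stalls with X in hand.

2. Tuesday's run has more J and flattens higher, at 0.197 M. A catalyst leaves an equilibrium where it stands, so I do not read this stop as an equilibrium.

3. I need a clock. Suppose the rate is k·cJ·cX·cE with cJ steady. Then w, the logarithm of cE/cX measured from its value at the start, grows in a straight line with time. I take cX and cE from cQ by the balance.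

4. In Friday's run, w is 0.154 at the first reading, 3.5 h. At the plateau it is 0.396.

5. Their ratio, times 3.5 h, gives 9.00 h for Friday's run. I call this the working life: the time a flask needs to reach its plateau w at the pace of its first reading. The same reading gives 9.97 h for Sunday's run and 7.51 h for Tuesday's run.

6. Monday's run repeats Friday's charge, and 220 h is 24.4 working lives. I therefore expect Friday's plateau again, 59.3% of X.

7. At equal X, Friday's run stands near its 13 h reading, later than its working life. Sunday's run stands before its first reading, inside its own. So I expect Sunday's run to be faster.

The forecast gives 1.05, faster and 60%, on these grounds: “this is not a true equilibrium: the catalyst is dying, with a lifetime of roughly 7–10 h”. My share for Monday's run is lower than its 60%.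

The flask gives 1.0, faster and 61.4%.

    J + X + E → Q + J (54.36 L² mol⁻² h⁻¹)
    2 E → Qa (0.2646 L mol⁻¹ h⁻¹)
    2 J → 2 Zu (5.976 L mol⁻¹ h⁻¹)

With Friday's charge, Q forms by the k1 step while E pairs off to Qa, with a first half-life of 4.20 h by that step alone. Meanwhile J pairs off to Zu, with a first half-life of 9.30 h by that step alone. Well past its working life of 9.00 h, Q still creeps up: Monday's run reaches 61.4% of the X charged at 220 h, more than the 59.3% read off Friday's plateau. In Sunday's run, with a working life of 9.97 h, a quarter of the X charged has become Q by 2.63 h, and half by 17.6 h, which is 1.77 working lives.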